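**Retrosynthetic overview**

1. The enone C=C is cut by a Claisen–Schmidt disconnection into ring-A acetophenone 13 and 2,2-dimethyl-2H-chromene-6-carbaldehyde 20; the acetyl group of 13 comes from ortho-lithiation of dihydrobenzofuran 9.
2. The dihydrofuran ring is opened at the C3–C3a bond (the CH2 and the aromatic carbon lying between the two ring-A oxygens); forward, this bond is made by Pd(OAc)2/PCy3-catalysed C(sp3)–H arylation of the open-chain aryl bromide 7.
3. Enabling feature: C3 is a methyl group on the stereogenic carbon C2, which hangs on O1 at C7a next to C3a, so palladium at C3a reaches a methyl C–H through a six-membered palladacycle. The unit O1–C2(H)(CH3)–C(OH)Me2 is the lactic acid skeleton, so C2 (R) comes from ethyl (S)-lactate by Mitsunobu inversion and the carbinol from the ester and two MeMgBr.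
4. Ring order: benzene ring A is bought (2-bromoresorcinol); the dihydrofuran ring closes in step 5; the pyran ring of the chromene is made on the other fragment in step 9 (aryl propargyl ether Claisen, oxa-6π); the fragments are joined last.

Key step: step 5

Remark on the chemistry: the only stereocentre (C2 of the dihydrofuran) is R; the desymmetrisation of 2-bromoresorcinol in step 1 is statistical, and the bis-ether and recovered diol are recycled.

**Route**

Step 1
Reactants: 1 2-bromobenzene-1,3-diol (2-bromoresorcinol)
Product: 2 2-bromo-3-(methoxymethoxy)phenol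
Conditions: NaH (1.0 equiv), THF/DMF, 0 °C; MOMCl (1.0 equiv), 0 °C to rt; chromatography
Reagents that add atoms: chloromethyl methyl ether (MOMCl), COCCl
Why: Williamson-type O-alkylation of the monophenoxide with one equivalent of the chloromethyl ether should give the mono-acetal as the main product of a statistical desymmetrisation.

Step 2
Reactants: 2 2-bromo-3-(methoxymethoxy)phenol; 3 ethyl (S)-lactate
Product: 4 ethyl (2R)-2-[2-bromo-3-(methoxymethoxy)phenoxy]propanoate
Conditions: PPh3, DIAD, THF, 0 °C to rt
Reagents that add atoms: none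
Why: Mitsunobu etherification of the acidic ortho-bromophenol with the secondary lactate alcohol is an SN2 displacement of the oxyphosphonium group, so the S centre of the lactate is inverted to the R centre that becomes C2 of the dihydrofuran.

Step 3
Reactants: 4 ethyl (2R)-2-[2-bromo-3-(methoxymethoxy)phenoxy]propanoate
Product: 6 (3R)-3-[2-bromo-3-(methoxymethoxy)phenoxy]-2-methylbutan-2-ol, via methyl ketone 5 (not isolated)
Conditions: MeMgBr (3 equiv), THF, −20 to 0 °C; then H2O
Reagents that add atoms: methylmagnesium bromide, C[Mg]Br
Why: Double Grignard addition to the ester through ketone 5 should give the tertiary carbinol, the aryl bromide and the acetal being inert to MeMgBr at or below 0 °C and the fast second addition outrunning enolisation at the stereocentre.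

Step 4
Reactants: 6 (3R)-3-[2-bromo-3-(methoxymethoxy)phenoxy]-2-methylbutan-2-ol
Product: 7 {[(3R)-3-[2-bromo-3-(methoxymethoxy)phenoxy]-2-methylbutan-2-yl]oxy}triethylsilane
Conditions: TESOTf, 2,6-lutidine, CH2Cl2, −40 to 0 °C
Reagents that add atoms: triethylsilyl trifluoromethanesulfonate, CC[Si](CC)(CC)OS(=O)(=O)C(F)(F)F
Why: Silylation of the hindered tertiary alcohol with a silyl triflate and a hindered pyridine base masks the hydroxyl group, which could otherwise bind palladium in the next step (C–O coupling or β-carbon elimination).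

Step 5
Reactants: 7 {[(3R)-3-[2-bromo-3-(methoxymethoxy)phenoxy]-2-methylbutan-2-yl]oxy}triethylsilane
Product: 9 triethyl({2-[(2R)-4-(methoxymethoxy)-2,3-dihydro-1-benzofuran-2-yl]propan-2-yl}oxy)silane, via six-membered palladacycle 8 (not isolated)
Conditions: Pd(OAc)2 (5 mol%), PCy3·HBF4 (10 mol%), PivOH (30 mol%), Cs2CO3 (1.5 equiv), mesitylene (0.05 M), 135 °C, argon
Reagents that add atoms: none
Why: Zerovalent palladium formed from Pd(OAc)2 and PCy3 inserts into the C–Br bond at the aromatic carbon flanked by the two oxygens, bromide is exchanged for pivalate, and pivalate-assisted concerted metalation–deprotonation of the methyl group on the ether stereocentre gives the six-membered palladacycle 8 of divalent palladium (Pd, C3a, C7a, O1, C2, C3), which reductively eliminates to form the C3–C3a bond. The closest known reaction type is the Pd(OAc)2/PCy3/pivalate-mediated intramolecular alkane arylation that converts 2-bromophenyl tert-alkyl ethers into 2,2-dialkyl-2,3-dihydrobenzofurans and N-(sec-alkyl)-2-bromoanilides into 2-substituted indolines. The five-membered dihydrofuran ring closes by C(sp2)–C(sp3) reductive elimination, that is by contraction of the six-membered palladacycle. No new stereocentre is formed: the R centre from lactate takes part in no bond change (activation of its own C–H would need a strained five-membered palladacycle with no stable product) and is carried into C2 unchanged. The step needs site selectivity for the lactate methyl over the geminal methyls of the silyloxy carbon and the acetal C–H bonds, and C–C reductive elimination over β-hydride elimination; only the lactate methyl gives a six-membered palladacycle (the geminal methyls would need a seven-membered one, the OCH2O group a five-membered one that can only revert by protonation), the rigid palladacycle and the bulky electron-rich phosphine favour reductive elimination, and the position of closure on the arene is fixed by the bromine.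

Step 6
Reactants: 9 triethyl({2-[(2R)-4-(methoxymethoxy)-2,3-dihydro-1-benzofuran-2-yl]propan-2-yl}oxy)silane
Product: 11 1-[(2R)-4-(methoxymethoxy)-2-{2-[(triethylsilyl)oxy]propan-2-yl}-2,3-dihydro-1-benzofuran-5-yl]ethan-1-one, via aryllithium 10 (not isolated)
Conditions: n-BuLi (1.3 equiv), TMEDA, THF, −20 to 0 °C; then MeC(O)N(OMe)Me, −78 °C to rt; then H2O
Reagents that add atoms: N-methoxy-N-methylacetamide, CON(C)C(C)=O
Why: Directed ortho-metalation: the methoxymethoxy group should direct n-BuLi to C5, its only free ortho position (the ring oxygen is a much weaker director for C7), and aryllithium 10 acylates the Weinreb amide to a stable chelate that releases the methyl ketone only on work-up.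

Step 7
Reactants: 11 1-[(2R)-4-(methoxymethoxy)-2-{2-[(triethylsilyl)oxy]propan-2-yl}-2,3-dihydro-1-benzofuran-5-yl]ethan-1-one
Product: 13 1-[(2R)-4-hydroxy-2-(2-hydroxypropan-2-yl)-2,3-dihydro-1-benzofuran-5-yl]ethan-1-one, via desilylated ketone 12 (not isolated)
Conditions: HCl (1.25 M in MeOH, catalytic), MeOH, 0 °C to rt
Reagents that add atoms: none
Why: Acid-catalysed methanolysis should remove the tertiary triethylsilyl ether and then, by acetal exchange, the methoxymethyl ether activated by the ortho carbonyl group, under conditions too mild to ionise the tertiary carbinol or open the dihydrofuran.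

Step 8
Reactants: 14 4-hydroxybenzaldehyde; 15 3-chloro-3-methylbut-1-yne
Product: 16 4-[(2-methylbut-3-yn-2-yl)oxy]benzaldehyde
Conditions: K2CO3, KI (cat.), CuI (cat.), acetone, 60 °C
Reagents that add atoms: none
Why: O-Propargylation of the phenoxide with the tertiary propargylic chloride, assisted by CuI, is the standard entry to 1,1-dimethylpropargyl aryl ethers.

Step 9
Reactants: 16 4-[(2-methylbut-3-yn-2-yl)oxy]benzaldehyde
Product: 20 2,2-dimethyl-2H-chromene-6-carbaldehyde, via allenyl dienone 17 (not isolated), via allenylphenol 18 (not isolated), via ortho-quinone methide 19 (not isolated)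
Conditions: N,N-diethylaniline, 190 °C
Reagents that add atoms: none
Why: Thermal aryl propargyl ether Claisen rearrangement ([3,3]), tautomerisation, 1,5-hydrogen shift and oxa-6π electrocyclisation should give the 2,2-dimethylchromene, and because the two ortho positions are equivalent only one product can form.

Step 10
Reactants: 13 1-[(2R)-4-hydroxy-2-(2-hydroxypropan-2-yl)-2,3-dihydro-1-benzofuran-5-yl]ethan-1-one; 20 2,2-dimethyl-2H-chromene-6-carbaldehyde
Product: 22 (E)-3-(2,2-dimethyl-2H-chromen-6-yl)-1-[(2R)-4-hydroxy-2-(2-hydroxypropan-2-yl)-2,3-dihydro-1-benzofuran-5-yl]prop-2-en-1-one (target), via aldol adduct 21 (not isolated)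
Conditions: KOH (10 equiv), EtOH, rt, argon; then dilute HCl to pH 5 at 0 °C
Reagents that add atoms: none
Why: Claisen–Schmidt condensation: the potassium enolate of the 2'-hydroxyacetophenone adds to the non-enolisable aldehyde and aldol 21 loses water by E1cB to the conjugated, thermodynamically favoured E enone, while the stereocentre is remote from any acidic position and is untouched.

**Compound list**

1 | 2-bromobenzene-1,3-diol (2-bromoresorcinol) | Oc1cccc(O)c1Br | starting material
2 | 2-bromo-3-(methoxymethoxy)phenol | COCOc1cccc(O)c1Br | intermediate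
3 | ethyl (2S)-2-hydroxypropanoate (ethyl (S)-lactate) | C[C@H](O)C(=O)OCC | starting material
4 | ethyl (2R)-2-[2-bromo-3-(methoxymethoxy)phenoxy]propanoate | CCOC(=O)[C@@H](C)Oc1cccc(OCOC)c1Br | intermediate
5 | (3R)-3-[2-bromo-3-(methoxymethoxy)phenoxy]butan-2-one (not isolated) | CC(=O)[C@@H](C)Oc1cccc(OCOC)c1Br | intermediate
6 | (3R)-3-[2-bromo-3-(methoxymethoxy)phenoxy]-2-methylbutan-2-ol | CC(C)(O)[C@@H](C)Oc1cccc(OCOC)c1Br | intermediate
7 | {[(3R)-3-[2-bromo-3-(methoxymethoxy)phenoxy]-2-methylbutan-2-yl]oxy}triethylsilane | CC[Si](CC)(CC)OC(C)(C)[C@@H](C)Oc1cccc(OCOC)c1Br | intermediate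
8 | six-membered palladacycle of divalent palladium: Pd bonded to the aryl carbon between the two oxygens and to the former lactate methyl carbon, PCy3 as ligand, configuration at the ether carbon as in 7 (not isolated) | COCOc1cccc2O[C@H](C[Pd-]([P+](C3CCCCC3)(C3CCCCC3)C3CCCCC3)c12)C(C)(C)O[Si](CC)(CC)CC | intermediate
9 | triethyl({2-[(2R)-4-(methoxymethoxy)-2,3-dihydro-1-benzofuran-2-yl]propan-2-yl}oxy)silane | COCOc1cccc2O[C@H](Cc12)C(C)(C)O[Si](CC)(CC)CC | intermediate
10 | 5-lithio derivative of 9 (not isolated) | COCOc1c([Li])ccc2O[C@H](Cc12)C(C)(C)O[Si](CC)(CC)CC | intermediate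
11 | 1-[(2R)-4-(methoxymethoxy)-2-{2-[(triethylsilyl)oxy]propan-2-yl}-2,3-dihydro-1-benzofuran-5-yl]ethan-1-one | COCOc1c(C(C)=O)ccc2O[C@H](Cc12)C(C)(C)O[Si](CC)(CC)CC | intermediate
12 | 1-[(2R)-2-(2-hydroxypropan-2-yl)-4-(methoxymethoxy)-2,3-dihydro-1-benzofuran-5-yl]ethan-1-one (not isolated) | COCOc1c(C(C)=O)ccc2O[C@H](Cc12)C(C)(C)O | intermediate
13 | 1-[(2R)-4-hydroxy-2-(2-hydroxypropan-2-yl)-2,3-dihydro-1-benzofuran-5-yl]ethan-1-one | CC(=O)c1ccc2c(c1O)C[C@H](C(C)(C)O)O2 | intermediate
14 | 4-hydroxybenzaldehyde | O=Cc1ccc(O)cc1 | starting material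
15 | 3-chloro-3-methylbut-1-yne | C#CC(C)(C)Cl | starting material
16 | 4-[(2-methylbut-3-yn-2-yl)oxy]benzaldehyde | C#CC(C)(C)Oc1ccc(C=O)cc1 | intermediate
17 | racemic 3-(3-methylbuta-1,2-dien-1-yl)-4-oxocyclohexa-1,5-diene-1-carbaldehyde (not isolated) | O=C1C=CC(C=O)=CC1C=C=C(C)C | intermediate
18 | 4-hydroxy-3-(3-methylbuta-1,2-dien-1-yl)benzaldehyde (not isolated) | CC(C)=C=Cc1cc(C=O)ccc1O | intermediate
19 | (3Z)-3-(3-methylbut-2-en-1-ylidene)-4-oxocyclohexa-1,5-diene-1-carbaldehyde (not isolated) | O=C1C=CC(C=O)=C/C1=C/C=C(C)C | intermediate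
20 | 2,2-dimethyl-2H-chromene-6-carbaldehyde | CC1(C)C=Cc2cc(C=O)ccc2O1 | intermediate
21 | 3-(2,2-dimethyl-2H-chromen-6-yl)-3-hydroxy-1-[(2R)-4-hydroxy-2-(2-hydroxypropan-2-yl)-2,3-dihydro-1-benzofuran-5-yl]propan-1-one, both carbinol epimers (not isolated) | CC1(C)C=Cc2cc(C(O)CC(=O)c3ccc4c(c3O)C[C@H](C(C)(C)O)O4)ccc2O1 | intermediate
22 | (E)-3-(2,2-dimethyl-2H-chromen-6-yl)-1-[(2R)-4-hydroxy-2-(2-hydroxypropan-2-yl)-2,3-dihydro-1-benzofuran-5-yl]prop-2-en-1-one (CNP0302034.2) | CC1(C)C=Cc2cc(/C=C/C(=O)c3ccc4c(c3O)C[C@H](C(C)(C)O)O4)ccc2O1 | target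

**Step count and risks**

Total step count: 10. Longest linear sequence: 8 (steps 1 to 7, then step 10).

Steps most likely to fail:

1. Step 5 (key step). The arylpalladium intermediate may be diverted before C–C bond formation, by β-hydride elimination from the palladacycle or by migration of palladium onto the acetal carbon followed by protonation, so that the bromide is only reduced. Oxidative addition at the bromide flanked by two alkoxy groups may also be slow. The fallback closes the same ring at the O1–C2 bond by known chemistry; it sets out from 2 and comes back at 9. Deprotonation and bromine–lithium exchange of 2 (n-BuLi, 2.2 equiv, THF, −78 °C) should give the dilithio species F1. With CuBr·SMe2 and prenyl bromide this gives 3-(methoxymethoxy)-2-(3-methylbut-2-en-1-yl)phenol F2. Acetylation (Ac2O, pyridine) gives the aryl acetate F3. Shi epoxidation with the L-fructose-derived ketone (KHSO5, K2CO3, MeCN–dimethoxymethane–H2O, 0 °C) should give the (S)-epoxide F4. K2CO3 in MeOH cleaves the acetate to the epoxy phenol F5, whose phenoxide opens the epoxide 5-exo at the secondary carbon with inversion to give the (R)-carbinol F6. Silylation as in step 4 returns to 9.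

2. Step 6. Lithiation may occur at the benzylic C3 position, followed by β-elimination of the ring oxygen and ring opening, or the amide may transfer a proton to the aryllithium instead of being acylated. The fallback replaces metalation by electrophilic ortho-formylation of the free phenol; it sets out from 9 and comes back at 13. HCl in MeOH removes both protecting groups to give the phenol diol F7. MgCl2, Et3N and paraformaldehyde in MeCN at reflux should formylate the only free ortho position to give the salicylaldehyde F8. MeMgBr (excess, THF, 0 °C) gives the benzylic alcohol F9 as a mixture of carbinol epimers. MnO2 (CH2Cl2, rt) should oxidise the benzylic alcohol selectively and return to 13.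

3. Step 3. Enolisation of ester 4 or of ketone 5 by the Grignard reagent may erode the configuration of the aryloxy stereocentre. The fallback forms the ether bond by epoxide opening at the tertiary-alcohol oxidation level, so that no carbonyl group ever flanks the stereocentre; it sets out from 2 and comes back at 6. Methyl (R)-lactate and MeMgBr give (3R)-2-methylbutane-2,3-diol F10. TsCl in pyridine sulfonylates the secondary hydroxyl group to give (2R)-3-hydroxy-3-methylbutan-2-yl 4-methylbenzenesulfonate F11. KOH closes it with inversion to (3S)-2,2,3-trimethyloxirane F12, which is distilled. Phenol 2 with K2CO3 in DMF at 100 °C (sealed tube) should open F12 at the less substituted carbon with a second inversion and return to 6.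

**Further compounds**

F1 | step 5 | lithium 2-lithio-3-(methoxymethoxy)phenoxide (not isolated) | COCOc1cccc(O[Li])c1[Li]
F2 | step 5 | 3-(methoxymethoxy)-2-(3-methylbut-2-en-1-yl)phenol | COCOc1cccc(O)c1CC=C(C)C
F3 | step 5 | 3-(methoxymethoxy)-2-(3-methylbut-2-en-1-yl)phenyl acetate | COCOc1cccc(OC(C)=O)c1CC=C(C)C
F4 | step 5 | 2-{[(2S)-3,3-dimethyloxiran-2-yl]methyl}-3-(methoxymethoxy)phenyl acetate | CC(=O)Oc1cccc(OCOC)c1C[C@@H]1OC1(C)C
F5 | step 5 | 2-{[(2S)-3,3-dimethyloxiran-2-yl]methyl}-3-(methoxymethoxy)phenol (not isolated) | COCOc1cccc(O)c1C[C@@H]1OC1(C)C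
F6 | step 5 | 2-[(2R)-4-(methoxymethoxy)-2,3-dihydro-1-benzofuran-2-yl]propan-2-ol | COCOc1cccc2O[C@H](Cc12)C(C)(C)O
F7 | step 6 | (2R)-2-(2-hydroxypropan-2-yl)-2,3-dihydro-1-benzofuran-4-ol | Oc1cccc2c1C[C@H](C(C)(C)O)O2
F8 | step 6 | (2R)-4-hydroxy-2-(2-hydroxypropan-2-yl)-2,3-dihydro-1-benzofuran-5-carbaldehyde | O=Cc1ccc2c(c1O)C[C@H](C(C)(C)O)O2
F9 | step 6 | (2R)-5-(1-hydroxyethyl)-2-(2-hydroxypropan-2-yl)-2,3-dihydro-1-benzofuran-4-ol, both carbinol epimers | CC(O)c1ccc2c(c1O)C[C@H](C(C)(C)O)O2
F10 | step 3 | (3R)-2-methylbutane-2,3-diol | C[C@@H](O)C(C)(C)O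
F11 | step 3 | (2R)-3-hydroxy-3-methylbutan-2-yl 4-methylbenzenesulfonate | C[C@@H](OS(=O)(=O)c1ccc(C)cc1)C(C)(C)O
F12 | step 3 | (3S)-2,2,3-trimethyloxirane | C[C@@H]1OC1(C)C
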